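All runs are simulated from invented constants; scatter was added.

The leftover substrate does not go away: over the last three readings of both runs it averages 1.90% of the charge, above the scatter of 0.5 percentage points, while Sunday's target reads 21.9% at 3.00 d and 21.9% at 6.00 d.

| setting | Sunday's | Saturday's | flask |
|---|---|---|---|
| substrate | 6.7 mM | 15 mM | 10 mM |
| remark | run made earlier | run made earlier |  |
| time |  |  | 6.0 d |

- Sunday's (time / d: substrate / %, target / %): 0.417: 15.9, 39.5; 1.25: 2.7, 23.1; 2.00: 2.2, 22.1; 3.00: 2.2, 21.9; 5.00: 2.3, 20.9; 6.00: 1.5, 21.9
- Saturday's (time / d: substrate / %, target / %): 1.04: 3.1, 21.3; 2.08: 2.0, 19.2; 3.00: 2.4, 19.6; 4.00: 2.7, 17.6; 5.00: 1.7, 17.7; 6.00: 1.0, 18.6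

(each reading ± 0.5 percentage points)

- the numbers in the tables scatter with a standard deviation of 0.5 percentage points
- the reaction counts as stopped when no species that holds the substrate changes by six tenths of a point or more over the second half of the time

- the state of affairs at 6.0 d: stopped, and by what, or still going (it is still moving / forward and back rates have come level)
- conversion of substrate at 6.0 d
- amount of target at 6.0 d, in percent of the substrate charged

So I take this flask to count as stopped by 6.0 d with forward and back rates level (equilibrium), at a conversion of 98.1%. For the target I freeze the last three readings of each run: they average 21.6% on Sunday and 18.0% on Saturday, lower at the larger charge. Dividing that gap by the logarithm of the ratio of the charges gives the loading loss, 4.5 points, the points of target given up per unit of the natural logarithm of the charge. Carried from Sunday's charge to 10 mM, it gives me 19.8% of target.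

The forecast says forward and back rates have come level, with conversion 98% (97.2% to 98.7%) and target 20.2% (18.8% to 21.5%), higher than my 19.8%, holding that the steady ratio of target to substrate “points to equilibrium rather than a stalled reaction”.

The state of the flask at 6.0 d is this: forward and back rates have come level, with conversion 98.2% and target 20.1%.

    substrate ⇌ target (K = 11.0, k = 0.175 /h)
    target ⇌ isomer of the product A (K = 2.40, k = 0.110 /h)
    isomer of the product A ⇌ isomer of the product B (K = 0.175, k = 0.0397 /h)
    2 substrate → homo dimer (k = 4.65 /M/h)

That target lies 0.30 points above my reckoning from the loading loss. Homo dimer, counted by the substrate it holds, stands at 21.2% in this flask at 6.00 d and at 38.3% in a neighbour flask charged with 25 mM. Carried from Saturday's charge to that neighbour, the loading loss of 4.5 points gives 15.7% of target, and the neighbour holds 15.8%.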